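Ring A, a 4,5,6-trisubstituted resorcinol monomethyl ether, is traced back to its cyclohexane-1,3-dione and aromatized last, so C4, C5 and C6 receive their carbon substituents as sp3 centres. The feature exploited is the 1,3-oxygen pattern at C1/C3 plus the identical 4-hydroxybenzyl groups on C4 and C6, which make the dione mirror-symmetric and its mono-O-methylation unambiguous. One pot joins a 2-benzylmalonate and an α-benzyl enone: conjugate addition makes C5–C6, acylation of the acetyl CH3 by one ester makes C1–C2 and closes the carbocycle, and hydrolysis expels the other ester as CO2. The enone precursor is a perbenzylated (E)-3-benzyl-6-arylhex-3-en-2-one that already carries ring B and its benzyl appendage.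

Key step: step 8

Remarks before the steps
- Assumption: the target has no stereocentre and no stereogenic double bond. The descriptors in 16–19 show the expected relative configuration of achiral or racemic material and do not affect the outcome.
- Numbering of ring A: C1 (OMe), C2 (H), C3 (OH), C4 and C6 (4-hydroxybenzyl), C5 (CH2CH2–ring B). Ring B is the 2-hydroxy-5-(4-hydroxybenzyl)phenyl ring.
- The enone is made by phosphonate olefination, not by a crossed aldol. An unsymmetrical ketone and an enolizable 3-arylpropanal would leave both the condensation site and self-condensation uncontrolled, whereas the phosphonate fixes the branch at C3.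
- Ring B is assembled by cross-coupling at a defined bromide, so no statistical functionalization of a symmetric bisphenol is needed. One electrophile, 4, supplies all three 4-oxybenzyl units.
- The ring-B oxygen is benzylated before the enone exists, because a free ortho phenol would close onto the enone to give a chroman.
- Methyl esters are the smallest available and match the methoxide base.
- A one-pot iodine–methanol aromatization is not used. It tends to etherify both oxygens and can iodinate the activated C2–H, so the enol ether is formed first and dehydrogenated separately.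

Step 1
Reactants: 1 methyl 3-(2-hydroxyphenyl)propanoate
Product: 2 methyl 3-(5-bromo-2-hydroxyphenyl)propanoate
Conditions: NBS (1.0 equiv), MeCN, 0 °C to rt
Reagents that add atoms: N-bromosuccinimide, O=C1CCC(=O)N1Br
Why: Electrophilic aromatic bromination of a free 2-alkylphenol is directed by the hydroxyl group to the unhindered para position, which is the ring-B carbon that has to carry the benzyl group.

Step 2
Reactants: 2 methyl 3-(5-bromo-2-hydroxyphenyl)propanoate
Product: 3 methyl 3-(2-benzyloxy-5-bromophenyl)propanoate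
Conditions: BnBr, K2CO3, DMF, rt
Reagents that add atoms: benzyl bromide, BrCc1ccccc1
Why: Williamson ether synthesis on the phenoxide leaves the methyl ester and the aryl bromide untouched and caps the oxygen that could otherwise lactonize or later add to the enone.

Step 3
Reactants: 3 methyl 3-(2-benzyloxy-5-bromophenyl)propanoate; 4 4-(benzyloxy)benzyl chloride
Product: 6 methyl 3-[2-benzyloxy-5-(4-benzyloxybenzyl)phenyl]propanoate, via benzylic zinc chloride 5 (not isolated)
Conditions: 4 (1.3 equiv), Zn dust, LiCl, THF, rt; then 3, Pd(OAc)2 (2 mol %), SPhos (4 mol %), THF, rt to 50 °C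
Reagents that add atoms: none
Why: Negishi coupling, in which LiCl-assisted zinc insertion into the benzylic chloride gives an ester-tolerant nucleophile and the electron-rich biarylphosphine lets zerovalent palladium insert into the deactivated aryl bromide, so the diarylmethane bond forms at one defined position.

Step 4
Reactants: 6 methyl 3-[2-benzyloxy-5-(4-benzyloxybenzyl)phenyl]propanoate
Product: 7 3-[2-benzyloxy-5-(4-benzyloxybenzyl)phenyl]propanal
Conditions: i-Bu2AlH (1.05 equiv), toluene, −78 °C; MeOH quench, aq. potassium sodium tartrate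
Reagents that add atoms: none
Why: Partial ester reduction stops at the aluminium hemiacetal, which is stable at −78 °C and releases the aldehyde only on work-up, as is routine for 3-arylpropanoates.

Step 5
Reactants: 8 diethyl (2-oxopropyl)phosphonate; 4 4-(benzyloxy)benzyl chloride
Product: 9 diethyl [1-(4-benzyloxyphenyl)-3-oxobutan-2-yl]phosphonate (racemic)
Conditions: NaH (1.0 equiv), THF–DMF, 0 °C; then 4, rt to 50 °C
Reagents that add atoms: none
Why: C-alkylation of the stabilized β-ketophosphonate anion with a reactive benzylic chloride takes place at the doubly activated carbon and thereby fixes the branch at C3 of the future enone.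

Step 6
Reactants: 7 3-[2-benzyloxy-5-(4-benzyloxybenzyl)phenyl]propanal; 9 diethyl [1-(4-benzyloxyphenyl)-3-oxobutan-2-yl]phosphonate
Product: 10 (E)-3-(4-benzyloxybenzyl)-6-[2-benzyloxy-5-(4-benzyloxybenzyl)phenyl]hex-3-en-2-one
Conditions: 9 (1.2 equiv), NaH (1.15 equiv), THF, 0 °C; then 7, 0 to 40 °C
Reagents that add atoms: none
Why: Horner–Wadsworth–Emmons olefination with the fully preformed, weakly basic phosphonate anion should place the acetyl group and the chain trans (E) as the less strained arrangement, and any Z isomer is an equally valid acceptor because the geometry is lost in step 8.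

Step 7
Reactants: 11 dimethyl malonate; 4 4-(benzyloxy)benzyl chloride
Product: 12 dimethyl 2-(4-benzyloxybenzyl)malonate
Conditions: 11 (2.5 equiv), NaH (1.1 equiv), THF–DMF, 0 °C; then 4, rt
Reagents that add atoms: none
Why: Malonic ester alkylation (SN2) with the malonate in excess limits double alkylation, and the aprotic medium avoids solvolysis of the ionizable 4-alkoxybenzyl chloride.

Step 8
Reactants: 10 (E)-3-(4-benzyloxybenzyl)-6-[2-benzyloxy-5-(4-benzyloxybenzyl)phenyl]hex-3-en-2-one; 12 dimethyl 2-(4-benzyloxybenzyl)malonate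
Product: 16 all-trans 4,6-bis(4-benzyloxybenzyl)-5-{2-[2-benzyloxy-5-(4-benzyloxybenzyl)phenyl]ethyl}cyclohexane-1,3-dione, via Michael adduct 13 (not isolated), via ring-closed keto ester 14 (not isolated), via keto acid 15 (not isolated)
Conditions: 12 (1.5 equiv), NaOMe (1.6 equiv), anhydrous MeOH–THF (1:1), about 1 M, 65 °C; then 2 M aq. NaOH, 75 °C; then 3 M HCl to pH 1, 70 °C
Reagents that add atoms: none
Why: The sodium enolate of 12 adds reversibly to the β-carbon (C4) of 10 and forms bond C5–C6 of ring A in δ-keto diester 13; proton exchange then gives the acetyl CH2 enolate, which attacks one of the geminal esters, forms bond C1–C2 and expels methoxide, and deprotonation of 14 to its vinylogous carboxylate is the sink that pulls the unfavourable addition equilibrium forward. The closest known reaction type is the Michael–Claisen (Michael–Dieckmann) annulation of alk-3-en-2-ones with malonates that leads to 5-alkylcyclohexane-1,3-diones, in which α-alkyl enones and 2-alkylmalonates have each been used, so the step is a known reaction applied to a more crowded pair. The one ring closes in a 6-(enolendo)-exo-trig mode, assisted by the fully substituted malonate carbon in the tether. C5 is formed without control, whereas C4 and C6 are α to carbonyl groups and should epimerize during the basic and acidic stages to the all-equatorial 4,5-trans-5,6-trans dione with a mirror plane through C2 and C5, and all three centres disappear in step 10. Only constitutional selectivity is needed, and the substrate secures it: carbonyl addition is reversible, C-acylation of the internal enolate would need a four-membered ring, an enol lactone from O-acylation is reopened by methoxide, the benzylic CH2 on the α-carbon of 10 is cross-conjugated and cannot shift the double bond, and the benzyl ether on ring B prevents oxa-Michael closure to a chroman. Aqueous NaOH then cleaves the remaining ester to 15, which loses CO2 as a β-keto acid on acidification.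

Step 9
Reactants: 16 all-trans 4,6-bis(4-benzyloxybenzyl)-5-{2-[2-benzyloxy-5-(4-benzyloxybenzyl)phenyl]ethyl}cyclohexane-1,3-dione
Product: 17 4,5-trans-5,6-trans-4,6-bis(4-benzyloxybenzyl)-5-{2-[2-benzyloxy-5-(4-benzyloxybenzyl)phenyl]ethyl}-3-methoxycyclohex-2-en-1-one (racemic)
Conditions: MeOH–CH2Cl2, HC(OMe)3 (2 equiv), p-TsOH·H2O (5 mol %), rt to 40 °C; aq. NaHCO3 work-up
Reagents that add atoms: methanol, CO; trimethyl orthoformate, COC(OC)OC
Why: Acid-catalysed enol ether formation from a vinylogous acid, with water removed by the orthoformate, gives the 3-methoxy enone, and because the two carbonyl groups of 16 are mirror images of each other only one constitution, formed as a racemate, can result.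

Step 10
Reactants: 17 4,5-trans-5,6-trans-4,6-bis(4-benzyloxybenzyl)-5-{2-[2-benzyloxy-5-(4-benzyloxybenzyl)phenyl]ethyl}-3-methoxycyclohex-2-en-1-one
Product: 21 2,4-bis(4-benzyloxybenzyl)-3-{2-[2-benzyloxy-5-(4-benzyloxybenzyl)phenyl]ethyl}-5-methoxyphenol, via selenide 18 (not isolated), via selenoxide 19 (not isolated), via dienone 20 (not isolated)
Conditions: LiN(i-Pr)2 (1.2 equiv), THF, −78 °C; PhSeCl (1.2 equiv), −78 to 0 °C; then H2O, AcOH, 30% H2O2, 0 °C to rt; chromatography to remove selenium residues
Reagents that add atoms: none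
Why: Kinetic deprotonation of the vinylogous ester at its α′ carbon (C6 in the numbering of 17, as in Stork–Danheiser chemistry), selenenylation anti to the C5 chain and selenoxide syn-elimination across C5–C6 remove two hydrogens, and dienone 20 tautomerizes at once to the phenol with OH at the former ketone carbon and OMe at the enol ether carbon.

Step 11
Reactants: 21 2,4-bis(4-benzyloxybenzyl)-3-{2-[2-benzyloxy-5-(4-benzyloxybenzyl)phenyl]ethyl}-5-methoxyphenol
Product: 22 2,4-bis(4-hydroxybenzyl)-3-{2-[2-hydroxy-5-(4-hydroxybenzyl)phenyl]ethyl}-5-methoxyphenol (CNP0134121.0)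
Conditions: H2 (1 atm), 10% Pd/C, THF–MeOH, rt
Reagents that add atoms: none
Why: Catalytic hydrogenolysis cleaves the four benzyl aryl ethers at their O–CH2Ph bonds, while the aryl methyl ether, the diarylmethane links and the bibenzyl bridge are inert under one atmosphere of hydrogen.

Compound list
1 | methyl 3-(2-hydroxyphenyl)propanoate | COC(=O)CCc1ccccc1O | starting material
2 | methyl 3-(5-bromo-2-hydroxyphenyl)propanoate | COC(=O)CCc1cc(Br)ccc1O | intermediate
3 | methyl 3-(2-benzyloxy-5-bromophenyl)propanoate | COC(=O)CCc1cc(Br)ccc1OCc1ccccc1 | intermediate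
4 | 4-(benzyloxy)benzyl chloride | ClCc1ccc(OCc2ccccc2)cc1 | starting material
5 | [4-(benzyloxy)benzyl]zinc chloride (THF solution containing LiCl) | Cl[Zn]Cc1ccc(OCc2ccccc2)cc1 | intermediate
6 | methyl 3-[2-benzyloxy-5-(4-benzyloxybenzyl)phenyl]propanoate | COC(=O)CCc1cc(Cc2ccc(OCc3ccccc3)cc2)ccc1OCc1ccccc1 | intermediate
7 | 3-[2-benzyloxy-5-(4-benzyloxybenzyl)phenyl]propanal | O=CCCc1cc(Cc2ccc(OCc3ccccc3)cc2)ccc1OCc1ccccc1 | intermediate
8 | diethyl (2-oxopropyl)phosphonate | CCOP(=O)(CC(C)=O)OCC | starting material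
9 | diethyl [1-(4-benzyloxyphenyl)-3-oxobutan-2-yl]phosphonate (racemic) | CCOP(=O)(OCC)C(Cc1ccc(OCc2ccccc2)cc1)C(C)=O | intermediate
10 | (E)-3-(4-benzyloxybenzyl)-6-[2-benzyloxy-5-(4-benzyloxybenzyl)phenyl]hex-3-en-2-one | CC(=O)/C(Cc1ccc(OCc2ccccc2)cc1)=C/CCc1cc(Cc2ccc(OCc3ccccc3)cc2)ccc1OCc1ccccc1 | intermediate
11 | dimethyl malonate | COC(=O)CC(=O)OC | starting material
12 | dimethyl 2-(4-benzyloxybenzyl)malonate | COC(=O)C(Cc1ccc(OCc2ccccc2)cc1)C(=O)OC | intermediate
13 | dimethyl 2-(4-benzyloxybenzyl)-2-{4-(4-benzyloxybenzyl)-1-[2-benzyloxy-5-(4-benzyloxybenzyl)phenyl]-5-oxohexan-3-yl}malonate (diastereomer mixture, racemic) | CC(=O)C(Cc1ccc(OCc2ccccc2)cc1)C(CCc1cc(Cc2ccc(OCc3ccccc3)cc2)ccc1OCc1ccccc1)C(Cc1ccc(OCc2ccccc2)cc1)(C(=O)OC)C(=O)OC | intermediate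
14 | methyl 1,3-bis(4-benzyloxybenzyl)-2-{2-[2-benzyloxy-5-(4-benzyloxybenzyl)phenyl]ethyl}-4,6-dioxocyclohexane-1-carboxylate (diastereomer mixture, present as its sodium enolate) | COC(=O)C1(Cc2ccc(OCc3ccccc3)cc2)C(=O)CC(=O)C(Cc2ccc(OCc3ccccc3)cc2)C1CCc1cc(Cc2ccc(OCc3ccccc3)cc2)ccc1OCc1ccccc1 | intermediate
15 | 1,3-bis(4-benzyloxybenzyl)-2-{2-[2-benzyloxy-5-(4-benzyloxybenzyl)phenyl]ethyl}-4,6-dioxocyclohexane-1-carboxylic acid (diastereomer mixture) | OC(=O)C1(Cc2ccc(OCc3ccccc3)cc2)C(=O)CC(=O)C(Cc2ccc(OCc3ccccc3)cc2)C1CCc1cc(Cc2ccc(OCc3ccccc3)cc2)ccc1OCc1ccccc1 | intermediate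
16 | 4,6-bis(4-benzyloxybenzyl)-5-{2-[2-benzyloxy-5-(4-benzyloxybenzyl)phenyl]ethyl}cyclohexane-1,3-dione, 4,5-trans-5,6-trans, achiral (mirror plane through C2 and C5) | O=C1CC(=O)[C@@H](Cc2ccc(OCc3ccccc3)cc2)[C@H](CCc2cc(Cc3ccc(OCc4ccccc4)cc3)ccc2OCc2ccccc2)[C@H]1Cc1ccc(OCc2ccccc2)cc1 | intermediate
17 | 4,6-bis(4-benzyloxybenzyl)-5-{2-[2-benzyloxy-5-(4-benzyloxybenzyl)phenyl]ethyl}-3-methoxycyclohex-2-en-1-one, 4,5-trans-5,6-trans, racemic (one enantiomer drawn) | O=C1C=C(OC)[C@@H](Cc2ccc(OCc3ccccc3)cc2)[C@H](CCc2cc(Cc3ccc(OCc4ccccc4)cc3)ccc2OCc2ccccc2)[C@H]1Cc1ccc(OCc2ccccc2)cc1 | intermediate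
18 | 6-phenylselanyl derivative of 17, selenium trans to the C5 chain, racemic | O=C1C=C(OC)[C@@H](Cc2ccc(OCc3ccccc3)cc2)[C@H](CCc2cc(Cc3ccc(OCc4ccccc4)cc3)ccc2OCc2ccccc2)[C@@]1(Cc1ccc(OCc2ccccc2)cc1)[Se]c1ccccc1 | intermediate
19 | selenoxide of 18 (configuration at selenium undefined), racemic | O=C1C=C(OC)[C@@H](Cc2ccc(OCc3ccccc3)cc2)[C@H](CCc2cc(Cc3ccc(OCc4ccccc4)cc3)ccc2OCc2ccccc2)[C@@]1(Cc1ccc(OCc2ccccc2)cc1)[Se](=O)c1ccccc1 | intermediate
20 | 2,4-bis(4-benzyloxybenzyl)-3-{2-[2-benzyloxy-5-(4-benzyloxybenzyl)phenyl]ethyl}-5-methoxycyclohexa-2,5-dien-1-one (racemic at C4) | O=C1C=C(OC)C(Cc2ccc(OCc3ccccc3)cc2)C(CCc2cc(Cc3ccc(OCc4ccccc4)cc3)ccc2OCc2ccccc2)=C1Cc1ccc(OCc2ccccc2)cc1 | intermediate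
21 | 2,4-bis(4-benzyloxybenzyl)-3-{2-[2-benzyloxy-5-(4-benzyloxybenzyl)phenyl]ethyl}-5-methoxyphenol | COc1cc(O)c(Cc2ccc(OCc3ccccc3)cc2)c(CCc2cc(Cc3ccc(OCc4ccccc4)cc3)ccc2OCc2ccccc2)c1Cc1ccc(OCc2ccccc2)cc1 | intermediate
22 | 2,4-bis(4-hydroxybenzyl)-3-{2-[2-hydroxy-5-(4-hydroxybenzyl)phenyl]ethyl}-5-methoxyphenol (CNP0134121.0, achiral) | COc1cc(O)c(Cc2ccc(O)cc2)c(CCc2cc(Cc3ccc(O)cc3)ccc2O)c1Cc1ccc(O)cc1 | target

Total step count: 11. Longest linear sequence: 9 steps (1 → 2 → 3 → 6 → 7 → 10 → 16 → 17 → 21 → 22, that is steps 1, 2, 3, 4, 6, 8, 9, 10 and 11).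

Steps most likely to fail

1. Step 8.
- Risk: the crowded conjugate addition may stall because the adduct reverts to its components faster than it cyclizes. Meanwhile the enone would be slowly consumed by self-condensation.
- Fallback: it sets out from 10 and unsubstituted dimethyl malonate 11. The same NaOMe annulation with the smaller secondary carbanion should give methyl 3-(4-benzyloxybenzyl)-2-{2-[2-benzyloxy-5-(4-benzyloxybenzyl)phenyl]ethyl}-4,6-dioxocyclohexane-1-carboxylate F1. Saponification and decarboxylation then give trans-4-(4-benzyloxybenzyl)-5-{2-[2-benzyloxy-5-(4-benzyloxybenzyl)phenyl]ethyl}cyclohexane-1,3-dione F2.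
- Return to the route: the missing benzyl group is attached after ring formation by γ-alkylation of the dione dianion (LiN(i-Pr)2, 2.2 equiv, THF–DMPU, −78 to 0 °C) with 4. The second deprotonation should occur at the unsubstituted C6 methylene, and this comes back to the route at 16.

2. Step 10.
- Risk: enolization at the hindered tertiary α′ carbon may be incomplete. The electron-rich phenol may also be over-oxidized by peroxide-activated selenium species as it forms.
- Fallback: it sets out from 17. Soft enolization (Me3SiOTf, Et3N, CH2Cl2, 0 °C) should give 3,4-trans-2,4-bis(4-benzyloxybenzyl)-3-{2-[2-benzyloxy-5-(4-benzyloxybenzyl)phenyl]ethyl}-5-methoxy-1-(trimethylsilyloxy)cyclohexa-1,5-diene F3.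
- Return to the route: Saegusa–Ito oxidation with Pd(OAc)2 (1.05 equiv, MeCN–THF, rt) dehydrogenates F3 through an oxa-π-allyl complex of divalent palladium and β-hydride elimination, with no strong base or peroxide present. Tautomerization of 20 brings it back to the route at 21.

3. Step 6.
- Risk: olefination by the α-branched phosphonate anion may be sluggish, which would leave the enolizable aldehyde time for self-aldol condensation.
- Fallback: it sets out from 7. A Morita–Baylis–Hillman reaction with but-3-en-2-one (DABCO, THF–H2O, rt) should give 3-{3-[2-benzyloxy-5-(4-benzyloxybenzyl)phenyl]-1-hydroxypropyl}but-3-en-2-one F4. Acetylation (Ac2O, DMAP, pyridine) then gives 1-[2-benzyloxy-5-(4-benzyloxybenzyl)phenyl]-4-methylidene-5-oxohexan-3-yl acetate F5.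
- Return to the route: commercial 4-benzyloxyphenylmagnesium bromide with CuBr·SMe2 (THF, −78 °C) adds to the terminal methylene and expels acetate (SN2′ addition–elimination). This builds the α-benzyl branch from the other side and comes back to the route at 10.

Further compounds
F1 | step 8 | methyl 3-(4-benzyloxybenzyl)-2-{2-[2-benzyloxy-5-(4-benzyloxybenzyl)phenyl]ethyl}-4,6-dioxocyclohexane-1-carboxylate (diastereomer mixture) | COC(=O)C1C(=O)CC(=O)C(Cc2ccc(OCc3ccccc3)cc2)C1CCc1cc(Cc2ccc(OCc3ccccc3)cc2)ccc1OCc1ccccc1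
F2 | step 8 | trans-4-(4-benzyloxybenzyl)-5-{2-[2-benzyloxy-5-(4-benzyloxybenzyl)phenyl]ethyl}cyclohexane-1,3-dione (racemic) | O=C1CC(=O)[C@@H](Cc2ccc(OCc3ccccc3)cc2)[C@H](CCc2cc(Cc3ccc(OCc4ccccc4)cc3)ccc2OCc2ccccc2)C1
F3 | step 10 | 3,4-trans-2,4-bis(4-benzyloxybenzyl)-3-{2-[2-benzyloxy-5-(4-benzyloxybenzyl)phenyl]ethyl}-5-methoxy-1-(trimethylsilyloxy)cyclohexa-1,5-diene (racemic) | COC1=CC(O[Si](C)(C)C)=C(Cc2ccc(OCc3ccccc3)cc2)[C@@H](CCc2cc(Cc3ccc(OCc4ccccc4)cc3)ccc2OCc2ccccc2)[C@@H]1Cc1ccc(OCc2ccccc2)cc1
F4 | step 6 | 3-{3-[2-benzyloxy-5-(4-benzyloxybenzyl)phenyl]-1-hydroxypropyl}but-3-en-2-one (racemic) | CC(=O)C(=C)C(O)CCc1cc(Cc2ccc(OCc3ccccc3)cc2)ccc1OCc1ccccc1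
F5 | step 6 | 1-[2-benzyloxy-5-(4-benzyloxybenzyl)phenyl]-4-methylidene-5-oxohexan-3-yl acetate (racemic) | CC(=O)OC(CCc1cc(Cc2ccc(OCc3ccccc3)cc2)ccc1OCc1ccccc1)C(=C)C(C)=O
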